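**Plan**
- **Cuts, in retrosynthetic order:** the O–CH2OMe acetal on the ring B phenol; C4–C5 of benzene ring A; the bond from the C5 carbon to the cinnamoyl C=O; O1–C2 of the dihydrofuran; C3–C3a (prenyl to pyranone).
- **Enabling feature:** C4, C3a, C7a, C7, C6 and the oxygen on C6 form the skeleton of a 2-pyranone whose 4-oxygen is O1 of the fused dihydrofuran ring. C5 with its cinnamoyl group is the methylene of a 6-(2-oxoalkyl) chain, so exchanging the ring oxygen for C5 turns a furo[3,2-c]pyran-4-one into the benzofuran.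
- **Forward order:** the purchased pyranone is prenylated at the future C3a, the dihydrofuran closes second (O1–C2), the cinnamoyl unit is joined to the 6-methyl carbon, and ring A closes last (C4–C5) at the expense of the pyranone.
- **Stereochemistry:** C2 is the only stereocentre. A Shi epoxidation with the D-fructose-derived ketone sets the (R)-epoxide, and its 5-exo opening with inversion gives (S). The E-alkene comes in with methyl p-coumarate.

Key step: step 7

Remark: atom labels follow benzofuran numbering, which matches furo[3,2-c]pyran-4-one numbering except that O5 becomes C5. Compounds 10 and 11 are drawn as keto tautomers although they will be largely enolised.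

Step 1
Reactants: 1 4-hydroxy-6-methyl-2H-pyran-2-one (slight excess); 2 prenyl acetate (3-methylbut-2-en-1-yl acetate)
Product: 3 4-hydroxy-6-methyl-3-(3-methylbut-2-en-1-yl)-2H-pyran-2-one
Conditions: NaH (1 equiv), THF–DMF, 0 °C; then 2, Pd(PPh3)4 (5 mol %), 60 °C
Reagents that add atoms: none
Why: Tsuji–Trost allylation, in which O-allylation of this acidic enol is reversible under Pd(0) because the pyranone oxide is itself a leaving group, so the material should collect in the C3-alkylated product, with attack at the unsubstituted terminus of the 1,1-dimethylallyl-palladium complex giving the linear prenyl group.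

Step 2
Reactants: 3 4-hydroxy-6-methyl-3-(3-methylbut-2-en-1-yl)-2H-pyran-2-one
Product: 4 4-(benzyloxy)-6-methyl-3-(3-methylbut-2-en-1-yl)-2H-pyran-2-one
Conditions: BnOH, PPh3, DIAD, THF, 0 °C to rt
Reagents that add atoms: benzyl alcohol, OCc1ccccc1
Why: Mitsunobu etherification uses the 4-OH (a vinylogous carboxylic acid) as pronucleophile and reacts at that oxygen, which avoids the C3 quaternisation possible with a benzyl halide and base and masks the oxidisable enol before step 3.

Step 3
Reactants: 4 4-(benzyloxy)-6-methyl-3-(3-methylbut-2-en-1-yl)-2H-pyran-2-one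
Product: 5 4-(benzyloxy)-3-{[(2R)-3,3-dimethyloxiran-2-yl]methyl}-6-methyl-2H-pyran-2-one
Conditions: D-fructose-derived Shi ketone (30 mol %), Oxone, K2CO3, Bu4NHSO4 (cat.), MeCN–dimethoxymethane / aq. borate–EDTA buffer (pH 10.5), 0 °C
Reagents that add atoms: Oxone (active component potassium peroxymonosulfate), [K+].[O-]S(=O)(=O)OO
Why: Shi asymmetric epoxidation, in which the chiral dioxirane meets the electron-rich trisubstituted alkene through the spiro transition state and, with the D-fructose-derived ketone, should deliver oxygen to the face that gives the (R)-epoxide, while the electron-poor pyranone double bonds and the benzyl ether are left alone.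

Step 4
Reactants: 5 4-(benzyloxy)-3-{[(2R)-3,3-dimethyloxiran-2-yl]methyl}-6-methyl-2H-pyran-2-one
Product: 7 (2S)-2-(2-hydroxypropan-2-yl)-6-methyl-2,3-dihydro-4H-furo[3,2-c]pyran-4-one, via free 4-hydroxy epoxide 6 (not isolated)
Conditions: H2 (1 atm), 10% Pd/C, K2CO3, MeOH, 0 °C to rt
Reagents that add atoms: none
Why: Hydrogenolysis of the vinylogous benzyl ester frees the 4-oxygen, whose potassium salt opens the epoxide by base-mediated 5-exo-tet SN2 attack at the less substituted carbon, so C2 forms with inversion ((R)-epoxide to (S)-dihydrofuran), in the way o-prenylphenol epoxides are closed to hydroxyisopropyl-dihydrobenzofurans.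

Step 5
Reactants: 8 methyl (E)-3-(4-hydroxyphenyl)prop-2-enoate (methyl p-coumarate)
Product: 9 methyl (E)-3-[4-(methoxymethoxy)phenyl]prop-2-enoate
Conditions: MOMCl, i-Pr2NEt, CH2Cl2, 0 °C to rt
Reagents that add atoms: chloromethyl methyl ether, COCCl
Why: Routine O-alkylation of a phenol with a chloromethyl ether gives an acetal that is inert to the amide base of step 6 and to the methoxide of step 7.

Step 6
Reactants: 7 (2S)-2-(2-hydroxypropan-2-yl)-6-methyl-2,3-dihydro-4H-furo[3,2-c]pyran-4-one; 9 methyl (E)-3-[4-(methoxymethoxy)phenyl]prop-2-enoate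
Product: 10 (2S)-2-(2-hydroxypropan-2-yl)-6-{(3E)-4-[4-(methoxymethoxy)phenyl]-2-oxobut-3-en-1-yl}-2,3-dihydro-4H-furo[3,2-c]pyran-4-one
Conditions: LiHMDS (3.3 equiv), THF, −78 °C; then 9, −78 to 0 °C; AcOH quench
Reagents that add atoms: none
Why: Vinylogous Claisen condensation known for 6-methyl-2-pyranone carbanions, in which, after the tertiary alkoxide, the 6-methyl group is the only site whose anion is delocalised into the lactone carbonyl, conjugate addition to the donor-substituted cinnamate is reversible, and the third equivalent of base removes the acidic methylene proton of 10 and so pulls the 1,2-acylation to completion.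

Step 7
Reactants: 10 (2S)-2-(2-hydroxypropan-2-yl)-6-{(3E)-4-[4-(methoxymethoxy)phenyl]-2-oxobut-3-en-1-yl}-2,3-dihydro-4H-furo[3,2-c]pyran-4-one
Product: 12 (E)-1-[(2S)-4,6-dihydroxy-2-(2-hydroxypropan-2-yl)-2,3-dihydro-1-benzofuran-5-yl]-3-[4-(methoxymethoxy)phenyl]prop-2-en-1-one, via ring-opened methyl ester 11 (not isolated)
Conditions: Mg(OMe)2 (commercial solution, 6 equiv), MeOH, reflux; poured into cold 1 M HCl (pH 3–4), immediate extraction
Reagents that add atoms: none
Why: Methoxide, helped by Mg(II) coordination, adds reversibly to the lactone carbonyl C4 and breaks the C4–O5 bond, leaving a methyl ester on C3a and a chelated 1,3-diketone on the chain from C7a (11); the diketone methylene carbon, the future C5, then attacks that ester, methoxide leaves again, and enolisation of the cyclohexenetrione to the phloroglucinol is the irreversible exit that drains the equilibrium, so O5 ends as the C6 hydroxyl and 12 is an isomer of 10. The closest known reaction type is the alkoxide- or Mg(OMe)2-induced Claisen recyclisation of 6-(2-oxoalkyl)-2-pyranones and of the related 3,5,7-triketo esters to acylphloroglucinols. Ring A closes in a 6-exo-trig Dieckmann-type acyl substitution, and the C3a=C7a double bond inside the dihydrofuran ring holds the ester and the nucleophilic chain cis for it. No stereocentre is created, C2 carries no acidic hydrogen and its C2–O1 bond is never broken, so the S configuration is retained. The step needs Claisen rather than aldol folding and a single acyl position: C3a bears no hydrogen and is locked in an enol ether, so it cannot act as an aldol donor, and C5 is the only acidic carbon that can reach the ester through a six-membered ring, which places the cinnamoyl group between the C4 and C6 hydroxyls. The enone is shielded from conjugate addition first as part of the diketonate and later as part of the chelated polyphenoxide, and the fast cold acid quench passes quickly through the near-neutral range in which flavanone closure is fastest.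

Step 8
Reactants: 12 (E)-1-[(2S)-4,6-dihydroxy-2-(2-hydroxypropan-2-yl)-2,3-dihydro-1-benzofuran-5-yl]-3-[4-(methoxymethoxy)phenyl]prop-2-en-1-one
Product: 13 (E)-1-[(2S)-4,6-dihydroxy-2-(2-hydroxypropan-2-yl)-2,3-dihydro-1-benzofuran-5-yl]-3-(4-hydroxyphenyl)prop-2-en-1-one
Conditions: 3 M aq. HCl (cat.), MeOH, rt, stopped as soon as 12 is consumed
Reagents that add atoms: none
Why: Acid-catalysed hydrolysis of an aryl MOM acetal, as practised on other 2',6'-dihydroxychalcones, should outrun both acid-mediated oxa-Michael closure to a flavanone and dehydration of the tertiary alcohol when temperature and contact time are kept low.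

**Compound list**
1 | 4-hydroxy-6-methyl-2H-pyran-2-one | CC1=CC(O)=CC(=O)O1 | starting material
2 | prenyl acetate | CC(C)=CCOC(C)=O | starting material
3 | 4-hydroxy-6-methyl-3-(3-methylbut-2-en-1-yl)-2H-pyran-2-one | CC1=CC(O)=C(CC=C(C)C)C(=O)O1 | intermediate
4 | 4-(benzyloxy)-6-methyl-3-(3-methylbut-2-en-1-yl)-2H-pyran-2-one | CC1=CC(OCc2ccccc2)=C(CC=C(C)C)C(=O)O1 | intermediate
5 | 4-(benzyloxy)-3-{[(2R)-3,3-dimethyloxiran-2-yl]methyl}-6-methyl-2H-pyran-2-one | CC1=CC(OCc2ccccc2)=C(C[C@H]2OC2(C)C)C(=O)O1 | intermediate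
6 | 3-{[(2R)-3,3-dimethyloxiran-2-yl]methyl}-4-hydroxy-6-methyl-2H-pyran-2-one | CC1=CC(O)=C(C[C@H]2OC2(C)C)C(=O)O1 | intermediate
7 | (2S)-2-(2-hydroxypropan-2-yl)-6-methyl-2,3-dihydro-4H-furo[3,2-c]pyran-4-one | CC(C)(O)[C@@H]1CC2=C(O1)C=C(C)OC2=O | intermediate
8 | methyl (E)-3-(4-hydroxyphenyl)prop-2-enoate | COC(=O)/C=C/c1ccc(O)cc1 | starting material
9 | methyl (E)-3-[4-(methoxymethoxy)phenyl]prop-2-enoate | COCOc1ccc(/C=C/C(=O)OC)cc1 | intermediate
10 | (2S)-2-(2-hydroxypropan-2-yl)-6-{(3E)-4-[4-(methoxymethoxy)phenyl]-2-oxobut-3-en-1-yl}-2,3-dihydro-4H-furo[3,2-c]pyran-4-one | CC(C)(O)[C@@H]1CC2=C(O1)C=C(CC(=O)/C=C/c3ccc(OCOC)cc3)OC2=O | intermediate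
11 | methyl (5S)-5-(2-hydroxypropan-2-yl)-2-{(5E)-6-[4-(methoxymethoxy)phenyl]-2,4-dioxohex-5-en-1-yl}-4,5-dihydrofuran-3-carboxylate | CC(C)(O)[C@@H]1CC(C(=O)OC)=C(CC(=O)CC(=O)/C=C/c2ccc(OCOC)cc2)O1 | intermediate
12 | (E)-1-[(2S)-4,6-dihydroxy-2-(2-hydroxypropan-2-yl)-2,3-dihydro-1-benzofuran-5-yl]-3-[4-(methoxymethoxy)phenyl]prop-2-en-1-one | CC(C)(O)[C@@H]1Cc2c(cc(O)c(C(=O)/C=C/c3ccc(OCOC)cc3)c2O)O1 | intermediate
13 | (E)-1-[(2S)-4,6-dihydroxy-2-(2-hydroxypropan-2-yl)-2,3-dihydro-1-benzofuran-5-yl]-3-(4-hydroxyphenyl)prop-2-en-1-one | CC(C)(O)[C@@H]1Cc2c(cc(O)c(C(=O)/C=C/c3ccc(O)cc3)c2O)O1 | target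

**Step count:** 8 steps in total. The longest linear sequence is 7 steps (steps 1–4 and 6–8, from 1).

**Steps most likely to fail**

**Step 7.**
- **Risk:** lactone opening may stall because the delocalised side-chain anion deactivates the pyranone, or the enone may be consumed by conjugate addition before the Claisen closure.
- **Fallback:** it sets out from 7 and builds the enone only after aromatisation. The dianion of 7 (LiHMDS) is acetylated with N-methoxy-N-methylacetamide to (2S)-2-(2-hydroxypropan-2-yl)-6-(2-oxopropyl)-2,3-dihydro-4H-furo[3,2-c]pyran-4-one F1. The Mg(OMe)2 recyclisation is then run on this enone-free, classical type of substrate and should give 1-[(2S)-4,6-dihydroxy-2-(2-hydroxypropan-2-yl)-2,3-dihydro-1-benzofuran-5-yl]ethanone F2. Both phenols are capped (NaH, 2.2 equiv, MOMCl, DMF) to give 1-[(2S)-2-(2-hydroxypropan-2-yl)-4,6-bis(methoxymethoxy)-2,3-dihydro-1-benzofuran-5-yl]ethanone F3. A Claisen–Schmidt condensation with commercial 4-(methoxymethoxy)benzaldehyde (KOH, EtOH) gives (E)-1-[(2S)-2-(2-hydroxypropan-2-yl)-4,6-bis(methoxymethoxy)-2,3-dihydro-1-benzofuran-5-yl]-3-[4-(methoxymethoxy)phenyl]prop-2-en-1-one F4. Aqueous HCl in MeOH removes all three acetals, and the route is rejoined at 13.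

**Step 6.**
- **Risk:** conjugate addition to the cinnamate may compete, or proton transfer from the product may stop the acylation part-way.
- **Fallback:** it sets out from 9 and 7 and replaces acylation by aldol addition and oxidation. DIBAL-H reduction of 9 gives (E)-3-[4-(methoxymethoxy)phenyl]prop-2-en-1-ol F5, and MnO2 gives (E)-3-[4-(methoxymethoxy)phenyl]prop-2-enal F6. The dianion of 7 adds 1,2 to this aldehyde, a well-known reaction of 6-methyl-2-pyranone anions. The product is (2S)-6-{(3E)-2-hydroxy-4-[4-(methoxymethoxy)phenyl]but-3-en-1-yl}-2-(2-hydroxypropan-2-yl)-2,3-dihydro-4H-furo[3,2-c]pyran-4-one F7, formed as both carbinol epimers. Dess–Martin periodinane buffered with NaHCO3 oxidises only the secondary allylic alcohol, and the route is rejoined at 10.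

**Step 8.**
- **Risk:** acid may induce oxa-Michael closure to flavanones or dehydration of the tertiary alcohol while the acetal is cleaved.
- **Fallback:** it sets out from 8 and removes the acid step altogether. Silylation (TBSCl, imidazole, DMF) gives methyl (E)-3-[4-(tert-butyldimethylsilyloxy)phenyl]prop-2-enoate F8. This ester acylates the dianion of 7 as in step 6 to give (2S)-6-{(3E)-4-[4-(tert-butyldimethylsilyloxy)phenyl]-2-oxobut-3-en-1-yl}-2-(2-hydroxypropan-2-yl)-2,3-dihydro-4H-furo[3,2-c]pyran-4-one F9. Under Mg(OMe)2 in refluxing MeOH, methoxide should cleave the aryl silyl ether in the same pot as the recyclisation. The cold acid quench then rejoins the route directly at 13.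

**Further compounds**
F1 | step 7 | (2S)-2-(2-hydroxypropan-2-yl)-6-(2-oxopropyl)-2,3-dihydro-4H-furo[3,2-c]pyran-4-one | CC(C)(O)[C@@H]1CC2=C(O1)C=C(CC(C)=O)OC2=O
F2 | step 7 | 1-[(2S)-4,6-dihydroxy-2-(2-hydroxypropan-2-yl)-2,3-dihydro-1-benzofuran-5-yl]ethanone | CC(C)(O)[C@@H]1Cc2c(cc(O)c(C(C)=O)c2O)O1
F3 | step 7 | 1-[(2S)-2-(2-hydroxypropan-2-yl)-4,6-bis(methoxymethoxy)-2,3-dihydro-1-benzofuran-5-yl]ethanone | CC(C)(O)[C@@H]1Cc2c(cc(OCOC)c(C(C)=O)c2OCOC)O1
F4 | step 7 | (E)-1-[(2S)-2-(2-hydroxypropan-2-yl)-4,6-bis(methoxymethoxy)-2,3-dihydro-1-benzofuran-5-yl]-3-[4-(methoxymethoxy)phenyl]prop-2-en-1-one | CC(C)(O)[C@@H]1Cc2c(cc(OCOC)c(C(=O)/C=C/c3ccc(OCOC)cc3)c2OCOC)O1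
F5 | step 6 | (E)-3-[4-(methoxymethoxy)phenyl]prop-2-en-1-ol | COCOc1ccc(/C=C/CO)cc1
F6 | step 6 | (E)-3-[4-(methoxymethoxy)phenyl]prop-2-enal | COCOc1ccc(/C=C/C=O)cc1
F7 | step 6 | (2S)-6-{(3E)-2-hydroxy-4-[4-(methoxymethoxy)phenyl]but-3-en-1-yl}-2-(2-hydroxypropan-2-yl)-2,3-dihydro-4H-furo[3,2-c]pyran-4-one (both carbinol epimers) | CC(C)(O)[C@@H]1CC2=C(O1)C=C(CC(O)/C=C/c3ccc(OCOC)cc3)OC2=O
F8 | step 8 | methyl (E)-3-[4-(tert-butyldimethylsilyloxy)phenyl]prop-2-enoate | COC(=O)/C=C/c1ccc(O[Si](C)(C)C(C)(C)C)cc1
F9 | step 8 | (2S)-6-{(3E)-4-[4-(tert-butyldimethylsilyloxy)phenyl]-2-oxobut-3-en-1-yl}-2-(2-hydroxypropan-2-yl)-2,3-dihydro-4H-furo[3,2-c]pyran-4-one | CC(C)(O)[C@@H]1CC2=C(O1)C=C(CC(=O)/C=C/c3ccc(O[Si](C)(C)C(C)(C)C)cc3)OC2=O
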